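## The problem

1. The target 21 is a trimer of two resveratrol units (a, c) and one oxyresveratrol unit (b). In the usual oligostilbene labels each unit has an aryl ring 1 on C7 and a resorcinol ring 2 (C9–C14) on C8, so ring B2 is the central benzene, ring B1 the 2,4-dihydroxyphenyl group on C7b, rings A1/C1 the 4-hydroxyphenyl groups and rings A2/C2 the 3,5-dihydroxyphenyl groups.
2. Ring B2 is pentasubstituted: it carries a trans-2,3-diaryl-2,3-dihydrofuran on C10b/C11b (C8a, C7a, O), a second one on C14b/C13b (C8c, C7c, O), and at C9b, between them, the methylene C8b of a seven-membered carbocycle (C8a–C9a–C10a–C7b–C8b–C9b–C10b) that ties ring A2 back to C7b.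
3. There are five stereocentres (7aS, 8aS, 7bS, 7cR, 8cR): each furan is trans, C7b stands to C8a as in the ampelopsin B series (H-7b trans to H-8a), and the second furan is separated from the other three centres by the aromatic ring B2, so no centre of the tetracyclic half can be expected to control it.
4. The feature that opens the problem is a hidden mirror plane: when the C7b–C10a bond is cut and the C7b=C8b double bond restored, the (7aS,8aS) furan and the (7cR,8cR) furan are mirror images across the plane through C12b, C9b and C8b, the stilbene is a meso compound, and rings A2 and C2 are enantiotopic.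
5. The second feature is the hydroxyl on C2b, ortho to C7b: it makes this stilbene an ortho-hydroxystyrene, which a chiral phosphoric acid can protonate at C8b to a hydrogen-bonded ortho-quinone methide with its cationic centre at C7b, within reach of C10a and of C10c alike.
6. One ring closure can therefore close the seven-membered ring, set C7b and decide the absolute configuration of the four furan centres; what remains is a question of relative configuration only, the syn placing of two trans-dihydrofurans on one benzene ring (meso against C2-symmetric).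
7. The sensitive points are the benzylic C7–O bonds, which ionise under acid, the electron-rich stilbene, which any achiral acid would cyclise to racemic product, and eight phenols that must be carried as ethers to the end.

## Retrosynthesis

**21 from 20 (seven O–CH3 bonds).** The phenols are carried as methyl ethers, which survive every step and come with the commercial building blocks. Only the C2b hydroxyl is free in 20, because the key step needs it. The forward reaction is a global ether cleavage on a compound that no longer holds an alkene.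

**20 from 18 (C7b–C10a bond).** Cutting here removes the seven-membered ring and one stereocentre and leaves the meso stilbene 18, which is achiral. The neighbouring cuts (C8b–C9b, C8a–C9a, or either furan) would all leave a chiral precursor whose absolute configuration would have to be bought separately. The forward reaction must protonate C8b, pass through the ortho-quinone methide 19, choose ring A2 over its enantiotopic twin C2, and set C7b trans to H-8a.

**18 from 16 and 17 (C7b–C1b bond).** A Heck reaction of styrene 16 with 2-iodo-5-methoxyphenol 17 brings in ring B1 with its hydroxyl already free. The alternative cut through C7b=C8b (Wittig or phosphonate olefination) would need either a protecting group on that hydroxyl or a benzylic halide at C8b next to two nucleophilic dimethoxyphenyl rings. The forward reaction must give the E-alkene without acid.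

**16 from 15, 14 and 13 (C8b=C7b, then the oxidation level of C8b).** The vinyl group comes from aldehyde 15 by methylenation, the aldehyde from alcohol 14, and the alcohol from ester 13. The ester is chosen as the form of C8b for the early steps because it tolerates Lewis acid, palladium catalysis, hydrogenation and acid.

**13 from 11 and 9 (four C–H bonds at C7a, C8a, C7c, C8c).** All four furan stereocentres are removed by going back to the flat, achiral benzodifuran 9. Heterogeneous hydrogenation should add hydrogen to both furans from the same face (through 10) and give the all-cis meso ester 11. Acid epimerisation at C7a and C7c only (through 12) then gives the trans,trans meso ester 13 with C8a and C8c still syn. A two-directional reaction under a chiral catalyst could not do this, because it would set both ends in the same absolute sense and give the C2-symmetric isomer.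

**9 from 6 and 7 (C7a–aryl and C7c–aryl bonds).** Two direct C–H arylations with 4-bromoanisole 7 (through 8) place rings A1 and C1 on the furan C2 positions of 6. This avoids a separate halogenation.

**6 from 4, and 4 from 1 and 2 (C8a–C10b and C8c–C14b; then O–C7a and O–C7c).** Double cyclodehydration of the bis(aryloxy ketone) 4 (through 5) forms both furan rings. Compound 4 comes from methyl 3,5-dihydroxybenzoate 1 and bromoketone 2 by double O-alkylation (through 3). Three commercial compounds thus give the whole carbon skeleton of units a, c and ring B2 in three steps.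

## Roads not taken

**Alternative 1:** the obvious linear plan. Cut the furan on C13b/C14b last (C8c–C14b and C7c–O bonds) from the tetracyclic phenol A1, itself made from an ε-viniferin-type stilbene by acid closure. The forward key step is a second dihydrofuran annulation on A1 under its own chiral catalyst. This needs three separate stereocontrol events: an enantioselective first furan, a diastereoselective ring closure, and a second furan set in the opposite absolute sense with no help from the remote centres. It also needs O11b told apart from O13b and C10b from C14b from the first step. The chosen plan treats both ends alike until one catalyst tells them apart.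

**Alternative 2:** the biomimetic plan. Cut both furans at once and form them by oxidative cross-coupling of oxyresveratrol with two resveratrol radicals, giving the unprotected meso trimer A2, then close the ring with acid. Radical coupling offers several regiochemical modes and homocoupling, gives no control of syn against anti placing of the furans, and delivers an octaphenol stilbene that would cyclise racemically under any acid. The chosen plan ends with the same ring closure but reaches the meso stilbene with defined relative configuration and a single free hydroxyl.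

**Alternative 3:** the two-directional asymmetric plan. Form both furans by double rhodium-carbene C–H insertion of the bis(diazo) compound A3 into its two 4-methoxybenzyl ethers with a chiral dirhodium tetracarboxylate. One chiral catalyst sets both ends in the same sense and should give the C2-symmetric ester A4, in which C7c and C8c have the configuration opposite to the one needed. The meso isomer would require two sequential insertions with both enantiomers of the catalyst on differentiated arms. The chosen plan obtains the meso relation from an achiral relay (same-face hydrogenation) and spends a chiral catalyst only once.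

Key step: step 10

Remark: precedent does not fix which enantiomer of the phosphoric acid selects ring A2; the one that gives 20 is chosen by trial.

## Steps

Step 1
Reactants: 1 methyl 3,5-dihydroxybenzoate; 2 2-bromo-1-(3,5-dimethoxyphenyl)ethan-1-one (2.2 equiv)
Product: 4 methyl 3,5-bis[2-(3,5-dimethoxyphenyl)-2-oxoethoxy]benzoate, via mono-ether 3 (not isolated)
Conditions: K2CO3, acetone, reflux
Reagents that add atoms: none
Why: Williamson ether synthesis; each phenoxide displaces the primary α-keto bromide, and the ester is inert to carbonate.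

Step 2
Reactants: 4 methyl 3,5-bis[2-(3,5-dimethoxyphenyl)-2-oxoethoxy]benzoate
Product: 6 methyl 3,5-bis(3,5-dimethoxyphenyl)benzo[1,2-b:5,4-b']difuran-4-carboxylate, via mono-benzofuran 5 (not isolated)
Conditions: Bi(OTf)3 (20 mol %), ClCH2CH2Cl, reflux
Reagents that add atoms: none
Why: Lewis-acid-catalysed cyclodehydration of α-aryloxy ketones (intramolecular Friedel–Crafts hydroxyalkylation, then loss of water) to 3-arylbenzofurans. Each closure should go to the ring carbon para to the other oxygen and ortho to the ester (C10b, then C14b), the preference known for 5-alkoxy-3-(2-oxoethoxy)benzoates, rather than to C12b between the two oxygens.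

Step 3
Reactants: 6 methyl 3,5-bis(3,5-dimethoxyphenyl)benzo[1,2-b:5,4-b']difuran-4-carboxylate; 7 4-bromoanisole (3 equiv)
Product: 9 methyl 3,5-bis(3,5-dimethoxyphenyl)-2,6-bis(4-methoxyphenyl)benzo[1,2-b:5,4-b']difuran-4-carboxylate, via mono-arylated benzodifuran 8 (not isolated)
Conditions: Pd(OAc)2 (10 mol %), PCy3·HBF4 (20 mol %), PivOH (0.6 equiv), K2CO3, DMA, 110 °C
Reagents that add atoms: none
Why: Palladium-catalysed direct C–H arylation of benzofurans at C2 by concerted metalation–deprotonation, known for 3-arylbenzofurans with aryl bromides. The two furan C2–H bonds are the most acidic C–H bonds and lie away from the crowded ester.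

Step 4
Reactants: 9 methyl 3,5-bis(3,5-dimethoxyphenyl)-2,6-bis(4-methoxyphenyl)benzo[1,2-b:5,4-b']difuran-4-carboxylate
Product: 11 methyl (2R,3S,5R,6S)-3,5-bis(3,5-dimethoxyphenyl)-2,6-bis(4-methoxyphenyl)-2,3,5,6-tetrahydrobenzo[1,2-b:5,4-b']difuran-4-carboxylate (all-cis, meso), via half-hydrogenated benzofuran 10 (not isolated)
Conditions: H2 (50 bar), 10% Pd/C, EtOAc–EtOH, 60 °C
Reagents that add atoms: none
Why: Heterogeneous hydrogenation of 2,3-diarylbenzofurans delivers both hydrogens from the catalyst face and gives cis-dihydrobenzofurans. In 10 the two aryl groups on the new sp3 carbons stand on one face of the flat tricycle, which can then lie on the metal only with its other face, so the second furan should take its hydrogens from the same side and place C8a and C8c syn.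

Step 5
Reactants: 11 methyl (2R,3S,5R,6S)-3,5-bis(3,5-dimethoxyphenyl)-2,6-bis(4-methoxyphenyl)-2,3,5,6-tetrahydrobenzo[1,2-b:5,4-b']difuran-4-carboxylate
Product: 13 methyl (2S,3S,5R,6R)-3,5-bis(3,5-dimethoxyphenyl)-2,6-bis(4-methoxyphenyl)-2,3,5,6-tetrahydrobenzo[1,2-b:5,4-b']difuran-4-carboxylate (both furans trans, meso), via half-epimerised ester 12 (not isolated)
Conditions: CF3SO3H (10 mol %), CH2Cl2, −20 to 0 °C
Reagents that add atoms: none
Why: Acid-induced cis-to-trans isomerisation of 2-(4-alkoxyphenyl)-2,3-dihydrobenzofurans: the benzylic C7–O bond ionises to a 4-methoxybenzyl cation and the phenol recloses to the more stable trans ring, while C8a and C8c are not touched and keep their syn relation. The methyl ester is a poorer nucleophile than the phenol and its participation is reversible under a non-nucleophilic acid.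

Step 6
Reactants: 13 methyl (2S,3S,5R,6R)-3,5-bis(3,5-dimethoxyphenyl)-2,6-bis(4-methoxyphenyl)-2,3,5,6-tetrahydrobenzo[1,2-b:5,4-b']difuran-4-carboxylate
Product: 14 [(2S,3S,5R,6R)-3,5-bis(3,5-dimethoxyphenyl)-2,6-bis(4-methoxyphenyl)-2,3,5,6-tetrahydrobenzo[1,2-b:5,4-b']difuran-4-yl]methanol
Conditions: LiAlH4, THF, 0 °C to reflux; basic aqueous work-up
Reagents that add atoms: none
Why: Hydride reduction of a di-ortho-substituted benzoate, which LiAlH4 reduces where milder hydrides fail. The basic work-up keeps the benzylic alcohol away from acid, which could ionise it next to the dimethoxyphenyl rings.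

Step 7
Reactants: 14 [(2S,3S,5R,6R)-3,5-bis(3,5-dimethoxyphenyl)-2,6-bis(4-methoxyphenyl)-2,3,5,6-tetrahydrobenzo[1,2-b:5,4-b']difuran-4-yl]methanol
Product: 15 (2S,3S,5R,6R)-3,5-bis(3,5-dimethoxyphenyl)-2,6-bis(4-methoxyphenyl)-2,3,5,6-tetrahydrobenzo[1,2-b:5,4-b']difuran-4-carbaldehyde
Conditions: Dess–Martin periodinane, CH2Cl2, 25 °C
Reagents that add atoms: none
Why: Dess–Martin oxidation of a hindered benzylic alcohol to the aldehyde under nearly neutral conditions; the aldehyde has no α-hydrogen and the stereocentres are not at risk.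

Step 8
Reactants: 15 (2S,3S,5R,6R)-3,5-bis(3,5-dimethoxyphenyl)-2,6-bis(4-methoxyphenyl)-2,3,5,6-tetrahydrobenzo[1,2-b:5,4-b']difuran-4-carbaldehyde
Product: 16 (2S,3S,5R,6R)-4-ethenyl-3,5-bis(3,5-dimethoxyphenyl)-2,6-bis(4-methoxyphenyl)-2,3,5,6-tetrahydrobenzo[1,2-b:5,4-b']difuran
Conditions: Ph3PCH3Br, KOtBu, THF, 0 to 25 °C
Reagents that add atoms: methyltriphenylphosphonium bromide, C[P+](c1ccccc1)(c1ccccc1)c1ccccc1.[Br-]
Why: Wittig methylenation; the unstabilised ylide adds even to di-ortho-substituted benzaldehydes and the medium is basic, so no benzylic cation can form.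

Step 9
Reactants: 16 (2S,3S,5R,6R)-4-ethenyl-3,5-bis(3,5-dimethoxyphenyl)-2,6-bis(4-methoxyphenyl)-2,3,5,6-tetrahydrobenzo[1,2-b:5,4-b']difuran; 17 2-iodo-5-methoxyphenol
Product: 18 2-[(E)-2-{(2S,3S,5R,6R)-3,5-bis(3,5-dimethoxyphenyl)-2,6-bis(4-methoxyphenyl)-2,3,5,6-tetrahydrobenzo[1,2-b:5,4-b']difuran-4-yl}ethenyl]-5-methoxyphenol (meso)
Conditions: Pd(OAc)2 (5 mol %), P(o-tol)3 (10 mol %), Et3N, DMF, 90 °C, under argon; chromatography on Et3N-deactivated silica
Reagents that add atoms: none
Why: Heck reaction; the arylpalladium species adds its aryl group to the unhindered terminal carbon of the styrene and syn β-hydride elimination gives the E-stilbene. The free ortho-hydroxyl is tolerated, and the basic medium and deactivated silica keep the acid-sensitive product from closing racemically.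

Step 10
Reactants: 18 2-[(E)-2-{(2S,3S,5R,6R)-3,5-bis(3,5-dimethoxyphenyl)-2,6-bis(4-methoxyphenyl)-2,3,5,6-tetrahydrobenzo[1,2-b:5,4-b']difuran-4-yl}ethenyl]-5-methoxyphenol (meso)
Product: 20 (7aS,8aS,7bS,7cR,8cR)-heptamethyl ether of the target (all hydroxyls methylated except the one on C2b of ring B1; seven-membered ring closed between C7b and C10a), via ortho-quinone methide 19 (not isolated)
Conditions: 3,3'-bis(2,4,6-triisopropylphenyl)-1,1'-binaphthyl-2,2'-diyl hydrogen phosphate (10 mol %, enantiomer chosen for the configuration of 20), toluene (0.01 M), 0 to 25 °C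
Reagents that add atoms: none
Why: Proposed new method: the phosphoric acid should protonate C8b of the ortho-hydroxystilbene 18, the only site that leaves a cation stabilised by the 2-hydroxy-4-methoxyphenyl ring, and hold the resulting ortho-quinone methide 19 as a contact ion pair through the hydrogen bond of the C2b hydroxyl to the phosphate; the closest known reaction type is the chiral-phosphoric-acid-catalysed enantioselective addition of indoles and electron-rich arenes to ortho-quinone methides generated in the flask from ortho-hydroxystyrenes, here made intramolecular and used to choose between two enantiotopic arenes, while the bond formed is that of the known protic-acid closure of 2,3-diaryl-4-styryl-dihydrobenzofurans to the ampelopsin B skeleton. The seven-membered ring (C8a–C9a–C10a–C7b–C8b–C9b–C10b) closes by a cationic Friedel–Crafts alkylation, 7-exo-trig with respect to the C7b=C1b bond of 19, at C10a, which is ortho to one methoxy group and para to the other. C7b is set by the substrate: the chain C9b–C8b–C7b should reach C10a without strain only in the boat-like arrangement that places ring B1 pseudo-equatorial, which gives H-7b trans to H-8a (7bS for 8aS), the relation of the ampelopsin B series. For that reason ring A2 can attack only one face of 19 and ring C2 only the mirror-image face, so the face shielding that the phosphate exerts on its bound quinone methide becomes a choice between the two rings. Attack by ring A2, which sits on the (7aS,8aS) furan, gives 20, attack by ring C2 would give its enantiomer, and no third ring closure is within reach because the carbons between the methoxy groups cannot span the ring and rings A1 and C1 are too far away. The selectivity needed is thus group selectivity between enantiotopic rings, which one chiral catalyst supplies, and with it the absolute configuration of all five stereocentres is fixed in one operation; the non-polar solvent and high dilution keep the ion pair tight and suppress intermolecular trapping.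

Step 11
Reactants: 20 (7aS,8aS,7bS,7cR,8cR)-heptamethyl ether of the target
Product: 21 CNP0154047.3, the (7aS,8aS,7bS,7cR,8cR)-octaphenol
Conditions: BBr3 (excess), CH2Cl2, −78 to 25 °C; then MeOH, H2O
Reagents that add atoms: none
Why: Exhaustive Lewis-acid cleavage of aryl methyl ethers, a known final step for permethylated resveratrol oligomers that hold trans-2-aryl-dihydrobenzofurans but no stilbene alkene. The trans furans are the thermodynamic isomers, so a reversible opening of a C7–O bond should close back to the same configuration.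

## Compound list

1 | methyl 3,5-dihydroxybenzoate | COC(=O)c1cc(O)cc(O)c1 | starting material
2 | 2-bromo-1-(3,5-dimethoxyphenyl)ethan-1-one | COc1cc(OC)cc(c1)C(=O)CBr | starting material
3 | methyl 3-[2-(3,5-dimethoxyphenyl)-2-oxoethoxy]-5-hydroxybenzoate (mono-ether) | COC(=O)c1cc(O)cc(OCC(=O)c2cc(OC)cc(OC)c2)c1 | intermediate
4 | methyl 3,5-bis[2-(3,5-dimethoxyphenyl)-2-oxoethoxy]benzoate | COC(=O)c1cc(OCC(=O)c2cc(OC)cc(OC)c2)cc(OCC(=O)c2cc(OC)cc(OC)c2)c1 | intermediate
5 | methyl 3-(3,5-dimethoxyphenyl)-6-[2-(3,5-dimethoxyphenyl)-2-oxoethoxy]-1-benzofuran-4-carboxylate (mono-benzofuran) | COC(=O)c1cc(OCC(=O)c2cc(OC)cc(OC)c2)cc2occ(-c3cc(OC)cc(OC)c3)c12 | intermediate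
6 | methyl 3,5-bis(3,5-dimethoxyphenyl)benzo[1,2-b:5,4-b']difuran-4-carboxylate | COC(=O)c1c2c(-c3cc(OC)cc(OC)c3)coc2cc2occ(-c3cc(OC)cc(OC)c3)c12 | intermediate
7 | 4-bromoanisole | COc1ccc(Br)cc1 | starting material
8 | methyl 3,5-bis(3,5-dimethoxyphenyl)-2-(4-methoxyphenyl)benzo[1,2-b:5,4-b']difuran-4-carboxylate (mono-arylated) | COC(=O)c1c2c(-c3cc(OC)cc(OC)c3)c(-c3ccc(OC)cc3)oc2cc2occ(-c3cc(OC)cc(OC)c3)c12 | intermediate
9 | methyl 3,5-bis(3,5-dimethoxyphenyl)-2,6-bis(4-methoxyphenyl)benzo[1,2-b:5,4-b']difuran-4-carboxylate | COC(=O)c1c2c(-c3cc(OC)cc(OC)c3)c(-c3ccc(OC)cc3)oc2cc2oc(-c3ccc(OC)cc3)c(-c3cc(OC)cc(OC)c3)c12 | intermediate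
10 | methyl (2R*,3S*)-3,5-bis(3,5-dimethoxyphenyl)-2,6-bis(4-methoxyphenyl)-2,3-dihydrobenzo[1,2-b:5,4-b']difuran-4-carboxylate (cis, racemic; 2R,3S enantiomer drawn) | COc1ccc([C@@H]2Oc3cc4oc(-c5ccc(OC)cc5)c(-c5cc(OC)cc(OC)c5)c4c(C(=O)OC)c3[C@@H]2c2cc(OC)cc(OC)c2)cc1 | intermediate
11 | methyl (2R,3S,5R,6S)-3,5-bis(3,5-dimethoxyphenyl)-2,6-bis(4-methoxyphenyl)-2,3,5,6-tetrahydrobenzo[1,2-b:5,4-b']difuran-4-carboxylate (all-cis, meso) | COc1ccc([C@@H]2Oc3cc4c(c(C(=O)OC)c3[C@@H]2c2cc(OC)cc(OC)c2)[C@@H](c2cc(OC)cc(OC)c2)[C@@H](c2ccc(OC)cc2)O4)cc1 | intermediate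
12 | methyl (2S*,3S*,5R*,6S*)-3,5-bis(3,5-dimethoxyphenyl)-2,6-bis(4-methoxyphenyl)-2,3,5,6-tetrahydrobenzo[1,2-b:5,4-b']difuran-4-carboxylate (one furan trans, one cis; racemic; 2S,3S,5R,6S enantiomer drawn) | COc1ccc([C@H]2Oc3cc4c(c(C(=O)OC)c3[C@@H]2c2cc(OC)cc(OC)c2)[C@@H](c2cc(OC)cc(OC)c2)[C@@H](c2ccc(OC)cc2)O4)cc1 | intermediate
13 | methyl (2S,3S,5R,6R)-3,5-bis(3,5-dimethoxyphenyl)-2,6-bis(4-methoxyphenyl)-2,3,5,6-tetrahydrobenzo[1,2-b:5,4-b']difuran-4-carboxylate (both furans trans, meso) | COc1ccc([C@H]2Oc3cc4c(c(C(=O)OC)c3[C@@H]2c2cc(OC)cc(OC)c2)[C@@H](c2cc(OC)cc(OC)c2)[C@H](c2ccc(OC)cc2)O4)cc1 | intermediate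
14 | [(2S,3S,5R,6R)-3,5-bis(3,5-dimethoxyphenyl)-2,6-bis(4-methoxyphenyl)-2,3,5,6-tetrahydrobenzo[1,2-b:5,4-b']difuran-4-yl]methanol | COc1ccc([C@H]2Oc3cc4c(c(CO)c3[C@@H]2c2cc(OC)cc(OC)c2)[C@@H](c2cc(OC)cc(OC)c2)[C@H](c2ccc(OC)cc2)O4)cc1 | intermediate
15 | (2S,3S,5R,6R)-3,5-bis(3,5-dimethoxyphenyl)-2,6-bis(4-methoxyphenyl)-2,3,5,6-tetrahydrobenzo[1,2-b:5,4-b']difuran-4-carbaldehyde | COc1ccc([C@H]2Oc3cc4c(c(C=O)c3[C@@H]2c2cc(OC)cc(OC)c2)[C@@H](c2cc(OC)cc(OC)c2)[C@H](c2ccc(OC)cc2)O4)cc1 | intermediate
16 | (2S,3S,5R,6R)-4-ethenyl-3,5-bis(3,5-dimethoxyphenyl)-2,6-bis(4-methoxyphenyl)-2,3,5,6-tetrahydrobenzo[1,2-b:5,4-b']difuran | COc1ccc([C@H]2Oc3cc4c(c(C=C)c3[C@@H]2c2cc(OC)cc(OC)c2)[C@@H](c2cc(OC)cc(OC)c2)[C@H](c2ccc(OC)cc2)O4)cc1 | intermediate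
17 | 2-iodo-5-methoxyphenol | COc1ccc(I)c(O)c1 | starting material
18 | 2-[(E)-2-{(2S,3S,5R,6R)-3,5-bis(3,5-dimethoxyphenyl)-2,6-bis(4-methoxyphenyl)-2,3,5,6-tetrahydrobenzo[1,2-b:5,4-b']difuran-4-yl}ethenyl]-5-methoxyphenol (meso stilbene) | COc1ccc([C@H]2Oc3cc4c(c(/C=C/c5ccc(OC)cc5O)c3[C@@H]2c2cc(OC)cc(OC)c2)[C@@H](c2cc(OC)cc(OC)c2)[C@H](c2ccc(OC)cc2)O4)cc1 | intermediate
19 | (E)-ortho-quinone methide from 18: 6-ylidene-3-methoxycyclohexa-2,4-dien-1-one whose exocyclic carbon C7b carries H and the CH2 (C8b) bound to C4 of the (2S,3S,5R,6R)-tetrahydrobenzodifuran | COc1ccc([C@H]2Oc3cc4c(c(C/C=C5\C=CC(OC)=CC5=O)c3[C@@H]2c2cc(OC)cc(OC)c2)[C@@H](c2cc(OC)cc(OC)c2)[C@H](c2ccc(OC)cc2)O4)cc1 | intermediate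
20 | (7aS,8aS,7bS,7cR,8cR)-heptamethyl ether of the target (free hydroxyl on C2b only) | COc1ccc([C@H]2Oc3cc4c(c5c3[C@@H]2c2cc(OC)cc(OC)c2[C@H](c2ccc(OC)cc2O)C5)[C@@H](c2cc(OC)cc(OC)c2)[C@H](c2ccc(OC)cc2)O4)cc1 | intermediate
21 | CNP0154047.3, (7aS,8aS,7bS,7cR,8cR)-octaphenol | Oc1ccc([C@H]2Oc3cc4c(c5c3[C@@H]2c2cc(O)cc(O)c2[C@H](c2ccc(O)cc2O)C5)[C@@H](c2cc(O)cc(O)c2)[C@H](c2ccc(O)cc2)O4)cc1 | target

## Step count and risks

Total steps: 11. Longest linear sequence: 11 (the route is fully linear from 1).

**Step 10 (key step, new method).** The most likely failure is poor discrimination between the enantiotopic rings A2 and C2, because the phosphate binds the quinone methide far from the bulky tetrahydrobenzodifuran and the arene offers no hydrogen-bond donor. Slow protonation by the weak acid, or closure with both orientations of ring B1 (loss of control at C7b), are also possible. Adventitious achiral acid would close the ring racemically. The fallback uses known chemistry and sets out from 18: cyclisation with an achiral acid (diphenyl phosphate or CF3CO2H, CH2Cl2, 0 °C), the protic-acid closure known for this stilbene class, should give 20 as a racemate together with its mirror image, the (7aR,8aR,7bR,7cS,8cS)-heptamethyl ether F1. The racemate would be resolved by preparative chromatography on a chiral stationary phase (amylose tris(3,5-dimethylphenylcarbamate)), and the route is rejoined at 20.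

**Step 4.** Hydrogen may add to the second furan from either face if 10 leaves the surface and re-adsorbs without a strong facial bias. The tetrasubstituted, doubly arylated furan double bonds may also resist reduction, or the benzylic C–O bonds formed may be hydrogenolysed. The fallback sets out from 9: ionic hydrogenation (Et3SiH, CF3CO2H, CH2Cl2), a known reduction of benzofurans through the C2 oxocarbenium ion, should give trans furans directly. Without a facial relay it would give 13 together with the C2-symmetric diastereomer as a racemate, methyl (2S,3S,5S,6S)-3,5-bis(3,5-dimethoxyphenyl)-2,6-bis(4-methoxyphenyl)-2,3,5,6-tetrahydrobenzo[1,2-b:5,4-b']difuran-4-carboxylate F2 and its enantiomer, the (2R,3R,5R,6R)-ester F3. Compound 13 is a diastereomer of these and would be separated by crystallisation or chromatography; F2 and F3 would be returned to 9 by dehydrogenation with 2,3-dichloro-5,6-dicyano-1,4-benzoquinone. The route is rejoined at 13, and step 5 is not needed.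

**Step 2.** The second ring closure may go to C12b, between the two oxygens, instead of the crowded C14b next to the ester, or may stall because the ester ends up flanked by two aryl groups. The fallback blocks C12b. It sets out from 2 and from commercial methyl 4-bromo-3,5-dihydroxybenzoate F4: double O-alkylation (K2CO3, acetone) gives methyl 4-bromo-3,5-bis[2-(3,5-dimethoxyphenyl)-2-oxoethoxy]benzoate F5, and cyclodehydration with Bi(OTf)3, now possible only at C10b and C14b, gives methyl 8-bromo-3,5-bis(3,5-dimethoxyphenyl)benzo[1,2-b:5,4-b']difuran-4-carboxylate F6. Hydrogenolysis of the aryl bromide (H2 1 bar, Pd/C, Et3N, EtOAc, 25 °C), mild enough to leave the furans alone, rejoins the route at 6.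

**Step 11.** The Lewis acid may ionise the benzylic C7–O bonds, and seven ethers may not all be cleaved, giving a mixture of opened, epimerised and under-demethylated phenols that cannot be purified as a free, air-sensitive octaphenol. The fallback changes the isolation to capture and release and sets out from 20. After the BBr3 treatment the crude phenol would be stirred briefly with dilute HCl in MeOH, to re-close any opened furan to the trans isomer, and then peracetylated (Ac2O, pyridine) to the octaacetate of 21 F7. This can be chromatographed and crystallised free of the by-products. Methanolysis (K2CO3, MeOH, 0 °C, under argon) rejoins the route at 21.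

## Further compounds

F1 | step 10 | (7aR,8aR,7bR,7cS,8cS)-heptamethyl ether, enantiomer of 20 | COc1ccc([C@@H]2Oc3cc4c(c5c3[C@H]2c2cc(OC)cc(OC)c2[C@@H](c2ccc(OC)cc2O)C5)[C@H](c2cc(OC)cc(OC)c2)[C@@H](c2ccc(OC)cc2)O4)cc1
F2 | step 4 | methyl (2S,3S,5S,6S)-3,5-bis(3,5-dimethoxyphenyl)-2,6-bis(4-methoxyphenyl)-2,3,5,6-tetrahydrobenzo[1,2-b:5,4-b']difuran-4-carboxylate (C2-symmetric, both furans trans) | COc1ccc([C@H]2Oc3cc4c(c(C(=O)OC)c3[C@@H]2c2cc(OC)cc(OC)c2)[C@H](c2cc(OC)cc(OC)c2)[C@@H](c2ccc(OC)cc2)O4)cc1
F3 | step 4 | methyl (2R,3R,5R,6R)-3,5-bis(3,5-dimethoxyphenyl)-2,6-bis(4-methoxyphenyl)-2,3,5,6-tetrahydrobenzo[1,2-b:5,4-b']difuran-4-carboxylate (enantiomer of F2) | COc1ccc([C@@H]2Oc3cc4c(c(C(=O)OC)c3[C@H]2c2cc(OC)cc(OC)c2)[C@@H](c2cc(OC)cc(OC)c2)[C@H](c2ccc(OC)cc2)O4)cc1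
F4 | step 2 | methyl 4-bromo-3,5-dihydroxybenzoate | COC(=O)c1cc(O)c(Br)c(O)c1
F5 | step 2 | methyl 4-bromo-3,5-bis[2-(3,5-dimethoxyphenyl)-2-oxoethoxy]benzoate | COC(=O)c1cc(OCC(=O)c2cc(OC)cc(OC)c2)c(Br)c(OCC(=O)c2cc(OC)cc(OC)c2)c1
F6 | step 2 | methyl 8-bromo-3,5-bis(3,5-dimethoxyphenyl)benzo[1,2-b:5,4-b']difuran-4-carboxylate | COC(=O)c1c2c(-c3cc(OC)cc(OC)c3)coc2c(Br)c2occ(-c3cc(OC)cc(OC)c3)c12
F7 | step 11 | octaacetate of 21 | CC(=O)Oc1ccc([C@H]2Oc3cc4c(c5c3[C@@H]2c2cc(OC(C)=O)cc(OC(C)=O)c2[C@H](c2ccc(OC(C)=O)cc2OC(C)=O)C5)[C@@H](c2cc(OC(C)=O)cc(OC(C)=O)c2)[C@H](c2ccc(OC(C)=O)cc2)O4)cc1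
A1 | alternative 1 | (7aS,8aS,7bS)-tetracyclic phenol: ampelopsin-B-type core with 2,4-dimethoxyphenyl on C7b, free hydroxyl on C13b, hydrogen on C14b, other phenols methylated | COc1ccc([C@H]2Oc3cc(O)cc4c3[C@@H]2c2cc(OC)cc(OC)c2[C@H](c2ccc(OC)cc2OC)C4)cc1
A2 | alternative 2 | unprotected meso trimer: (E)-stilbene of oxyresveratrol with (7aS,8aS) and (7cR,8cR) trans-dihydrofurans on ring B2 | Oc1ccc([C@H]2Oc3cc4c(c(/C=C/c5ccc(O)cc5O)c3[C@@H]2c2cc(O)cc(O)c2)[C@@H](c2cc(O)cc(O)c2)[C@H](c2ccc(O)cc2)O4)cc1
A3 | alternative 3 | methyl 2,6-bis[diazo(3,5-dimethoxyphenyl)methyl]-3,5-bis[(4-methoxyphenyl)methoxy]benzoate | COC(=O)c1c(C(=[N+]=[N-])c2cc(OC)cc(OC)c2)c(OCc2ccc(OC)cc2)cc(OCc2ccc(OC)cc2)c1C(=[N+]=[N-])c1cc(OC)cc(OC)c1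
A4 | alternative 3 | methyl (2R,3S,5S,6R)-3,5-bis(3,5-dimethoxyphenyl)-2,6-bis(4-methoxyphenyl)-2,3,5,6-tetrahydrobenzo[1,2-b:5,4-b']difuran-4-carboxylate (C2-symmetric, both furans cis) | COc1ccc([C@@H]2Oc3cc4c(c(C(=O)OC)c3[C@@H]2c2cc(OC)cc(OC)c2)[C@H](c2cc(OC)cc(OC)c2)[C@H](c2ccc(OC)cc2)O4)cc1
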